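**Plan**

1. Numbering: five-membered ring C1 (quaternary, Me)–C2–C3–C4 (OH, i-Pr)–C5 (H); seven-membered ring C5–C6 (O-aroyl)–C7 (C=O)–C8 (OH, Me)–C9 (OH)–C10–C1; β is the face of the C1 methyl.
2. Retrosynthetic cuts, in order: the C6–O acyl bond; the C4–isopropyl bond (ketone at C4); the C5–H/C6–O pair (hydroboration of a C5=C6 alkene); the C8/C9 diol (osmylation of C8=C9); the C5=C6 bond itself, cut as an aldol condensation between C5 of a cyclopentanone and a C6 aldehyde; then the chain at C7–C8 (vinyllithium + oxalate), C8=C9 (Wittig) and C1–C10 (Claisen).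
3. Forward order: the five-membered ring comes from 3-methylcyclopent-2-en-1-one, the chain C10 to C6 is built on it, the seven-membered ring is closed by the C5–C6 bond, then the rings are oxygenated and the ester is attached.
4. Feature that makes the closure possible: C5 is the α-carbon of a carbonyl at C4 (the later carbinol) in the five-membered ring and C6 bears oxygen, so C4(O)–C5–C6(O) across the ring-fusion carbon is an aldol retron; a ketal at C7 leaves the C6 aldehyde without α-hydrogen and the (Z)-C8=C9 bond pre-folds the seven-membered ring.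
5. Stereochemistry: C1 from a CBS reduction relayed by suprafacial Claisen rearrangement; C8/C9 and C5/C6 from syn additions (OsO4, BH3) anti to the C1 methyl; C4 from organocerium addition anti to the C5–C6 bond. The closure is run as a condensation because attack of the C1-tethered chain on trigonal C5 would give the cis ring fusion.

Key step: step 10

**Route**

Step 1
Reactants: 1 3-methylcyclopent-2-en-1-one
Product: 2 (R)-3-methylcyclopent-2-en-1-ol
Conditions: (S)-1-methyl-3,3-diphenyltetrahydro-1H,3H-pyrrolo[1,2-c][1,3,2]oxazaborole (10 mol %), BH3·SMe2 (0.6 equiv), THF, -20 °C; then MeOH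
Reagents that add atoms: none
Why: Corey–Bakshi–Shibata reduction: with the alkenyl carbon as the larger carbonyl substituent the (S)-oxazaborolidine–borane complex should deliver hydride to one carbonyl face and give the (R)-allylic alcohol by 1,2-reduction, which fixes the absolute configuration of the whole route.

Step 2
Reactants: 2 (R)-3-methylcyclopent-2-en-1-ol; 3 triethyl orthoacetate
Product: 5 ethyl 2-[(R)-1-methylcyclopent-2-en-1-yl]acetate, via ketene acetal 4 (not isolated)
Conditions: 3 (6 equiv), EtCO2H (5 mol %), 140 °C, EtOH distilled off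
Reagents that add atoms: none
Why: Johnson–Claisen rearrangement: ketene acetal 4 should rearrange suprafacially on the ring face that carries the C–O bond, so the carbinol configuration is transferred to the new quaternary centre C1 (methyl and CH2CO2Et), while the former carbinol carbon becomes the C4=C5 alkene that later serves as the masked C4 ketone.

Step 3
Reactants: 5 ethyl 2-[(R)-1-methylcyclopent-2-en-1-yl]acetate
Product: 6 2-[(R)-1-methylcyclopent-2-en-1-yl]acetaldehyde
Conditions: i-Bu2AlH (1.05 equiv), CH2Cl2, -78 °C; aq. potassium sodium tartrate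
Reagents that add atoms: none
Why: Low-temperature i-Bu2AlH reduction of an ester should stop at the aluminium hemiacetal and release the aldehyde only on work-up.

Step 4
Reactants: 6 2-[(R)-1-methylcyclopent-2-en-1-yl]acetaldehyde
Product: 7 (R)-3-[(Z)-3-iodobut-2-en-1-yl]-3-methylcyclopent-1-ene
Conditions: EtPPh3I (1.2 equiv), n-BuLi, THF, 0 °C; I2, -78 °C; NaN(SiMe3)2, -78 to -20 °C; then 6, -78 °C
Reagents that add atoms: ethyltriphenylphosphonium iodide CC[P+](c1ccccc1)(c1ccccc1)c1ccccc1.[I-]; iodine II
Why: Stork–Zhao olefination (Wittig reaction of an α-iodo ylide): kinetic, cis-selective oxaphosphetane formation should give the (Z)-2-iodoalkene with iodine cis to the C10 methylene, the geometry needed later for a ring alkene.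

Step 5
Reactants: 7 (R)-3-[(Z)-3-iodobut-2-en-1-yl]-3-methylcyclopent-1-ene; 8 dimethyl oxalate
Product: 10 methyl (Z)-3-methyl-5-[(R)-1-methylcyclopent-2-en-1-yl]-2-oxopent-3-enoate, via vinyllithium 9 (not isolated)
Conditions: t-BuLi (2.1 equiv), Et2O, -78 °C; then added to 8 (3 equiv), THF, -78 °C; aq. NH4Cl
Reagents that add atoms: none
Why: Iodine–lithium exchange is stereoretentive and vinyllithium 9, added to excess oxalate, should be acylated once only because the tetrahedral adduct persists until the quench, giving the α-keto ester with C7 cis to C10.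

Step 6
Reactants: 10 methyl (Z)-3-methyl-5-[(R)-1-methylcyclopent-2-en-1-yl]-2-oxopent-3-enoate
Product: 11 methyl (Z)-2,2-dimethoxy-3-methyl-5-[(R)-1-methylcyclopent-2-en-1-yl]pent-3-enoate
Conditions: Me3SiOMe (3 equiv), Me3SiOTf (10 mol %), CH2Cl2, -78 to -30 °C; pyridine
Reagents that add atoms: methoxytrimethylsilane CO[Si](C)(C)C
Why: Silyl-transfer ketalisation with Me3SiOMe and catalytic Me3SiOTf should convert the strongly electrophilic α-keto carbonyl into its dimethyl ketal under aprotic low-temperature conditions that leave the (Z)-alkene unchanged, which makes C7 a quaternary centre without α-hydrogen.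

Step 7
Reactants: 11 methyl (Z)-2,2-dimethoxy-3-methyl-5-[(R)-1-methylcyclopent-2-en-1-yl]pent-3-enoate
Product: 13 methyl (Z)-5-[(1R)-3-hydroxy-1-methylcyclopentyl]-2,2-dimethoxy-3-methylpent-3-enoate (both carbinol epimers), via B-alkyl-9-BBN adduct 12 (not isolated)
Conditions: 9-borabicyclo[3.3.1]nonane (1.3 equiv), THF, 0 °C to rt; then 30% H2O2, aq. NaHCO3, 0 °C
Reagents that add atoms: hydrogen peroxide OO
Why: Hydroboration–oxidation: the bulky 9-BBN should react only with the cis-disubstituted cyclopentene and not with the hindered trisubstituted alkene, with boron going to C4 away from the quaternary C1, and oxidation with retention gives the C4 alcohol whose configuration is irrelevant since it is oxidised in step 9.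

Step 8
Reactants: 13 methyl (Z)-5-[(1R)-3-hydroxy-1-methylcyclopentyl]-2,2-dimethoxy-3-methylpent-3-enoate
Product: 14 (3R)-3-[(Z)-5-hydroxy-4,4-dimethoxy-3-methylpent-2-en-1-yl]-3-methylcyclopentan-1-ol (both carbinol epimers)
Conditions: LiAlH4, THF, 0 °C; H2O, aq. NaOH
Reagents that add atoms: none
Why: LiAlH4 reduction of the ester to the primary alcohol should leave ketal and alkene untouched.

Step 9
Reactants: 14 (3R)-3-[(Z)-5-hydroxy-4,4-dimethoxy-3-methylpent-2-en-1-yl]-3-methylcyclopentan-1-ol
Product: 15 (Z)-2,2-dimethoxy-3-methyl-5-[(R)-1-methyl-3-oxocyclopentyl]pent-3-enal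
Conditions: Dess–Martin periodinane (2.6 equiv), pyridine, CH2Cl2, 0 °C to rt
Reagents that add atoms: none
Why: Dess–Martin oxidation should convert the secondary and the primary alcohol in one operation under buffered conditions, and the resulting aldehyde cannot enolise because C7 is quaternary.

Step 10
Reactants: 15 (Z)-2,2-dimethoxy-3-methyl-5-[(R)-1-methyl-3-oxocyclopentyl]pent-3-enal
Product: 17 (8aR)-5,5-dimethoxy-6,8a-dimethyl-1,2,8,8a-tetrahydroazulen-3(5H)-one, via aldol adduct 16 (not isolated)
Conditions: KOH (0.3 equiv), MeOH (0.01 M), 0 to 45 °C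
Reagents that add atoms: none
Why: Reversible enolisation of the C4 ketone gives the C4–C5 enolate, which adds to the aldehyde C6 to close the seven-membered ring, and E1cB loss of water from β-hydroxy ketone 16 then gives the conjugated C5=C6 enone irreversibly. The closest known reaction type is the intramolecular aldol (Claisen–Schmidt) condensation of a cycloalkanone with a tethered non-enolisable aldehyde. The seven-membered ring closes in the 7-(enolexo)-exo-trig mode, the enolate double bond lying outside the new ring. No stereocentre is created in the isolated product: C5 and C6 of adduct 16 are deliberately erased, because attack of the C1-tethered aldehyde on trigonal C5 can only take place on the face of the tether and would fix the cis ring fusion, whereas the C5=C6 alkene lets step 13 set the trans fusion under control of the C1 methyl. Regioselectivity (C5 against C3 enolate) is secured by the substrate, since only attack from C5 gives a fused seven-membered ring, attack from C3 would need a bridged nine-membered ring, and the two enolates interconvert. Chemoselectivity is secured by the quaternary C7 ketal, which leaves the aldehyde without α-hydrogen, and by the (Z)-C8=C9 alkene, which holds C6 close to C5.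

Step 11
Reactants: 17 (8aR)-5,5-dimethoxy-6,8a-dimethyl-1,2,8,8a-tetrahydroazulen-3(5H)-one
Product: 18 (6S,7S,8aR)-6,7-dihydroxy-5,5-dimethoxy-6,8a-dimethyl-1,2,6,7,8,8a-hexahydroazulen-3(5H)-one
Conditions: OsO4 (5 mol %), N-methylmorpholine N-oxide (1.5 equiv), acetone/H2O 5:1, 0 °C to rt; aq. Na2SO3
Reagents that add atoms: N-methylmorpholine N-oxide C[N+]1([O-])CCOCC1; water O
Why: Catalytic OsO4 dihydroxylation: the isolated trisubstituted C8=C9 alkene should react in preference to the electron-poor enone and osmium should add syn from the α-face, anti to the pseudo-axial C1 methyl, which sets C8 and C9 (both hydroxyls α).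

Step 12
Reactants: 18 (6S,7S,8aR)-6,7-dihydroxy-5,5-dimethoxy-6,8a-dimethyl-1,2,6,7,8,8a-hexahydroazulen-3(5H)-one
Product: 19 (6S,7S,8aR)-3,3,5,5-tetramethoxy-6,8a-dimethyl-1,2,3,5,6,7,8,8a-octahydroazulene-6,7-diol 6,7-acetonide
Conditions: Me2C(OMe)2 (10 equiv), HC(OMe)3 (5 equiv), MeOH, camphorsulfonic acid (5 mol %), rt; Et3N
Reagents that add atoms: 2,2-dimethoxypropane COC(C)(C)OC; trimethyl orthoformate COC(OC)OC
Why: Acid-catalysed acetalisation: the cis-diol should close the five-membered acetonide and the orthoformate then drives the C4 carbonyl to its dimethyl ketal, which removes the only borane-reducible group and leaves the C5=C6 alkene in place because neither C1 nor C7 carries a hydrogen for double-bond migration.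

Step 13
Reactants: 19 (6S,7S,8aR)-3,3,5,5-tetramethoxy-6,8a-dimethyl-1,2,3,5,6,7,8,8a-octahydroazulene-6,7-diol 6,7-acetonide
Product: 21 (3aS,4R,6S,7S,8aR)-3,3,5,5-tetramethoxy-6,8a-dimethyldecahydroazulene-4,6,7-triol 6,7-acetonide, via alkylborane 20 (not isolated)
Conditions: BH3·SMe2 (5 equiv), THF, 0 to 45 °C; then aq. NaOH, 30% H2O2, 0 °C to rt
Reagents that add atoms: hydrogen peroxide OO
Why: Hydroboration–oxidation: BH3 should add syn with boron on C6 (the only alkene carbon bearing hydrogen) and hydrogen on C5 from the α-face, anti to the β-methyl groups on C1 and C8 (the sense known for Δ5-steroids, which give 5α-H and 6α-OH), and oxidation with retention gives the trans ring fusion and the 6α-alcohol together.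

Step 14
Reactants: 21 (3aS,4R,6S,7S,8aR)-3,3,5,5-tetramethoxy-6,8a-dimethyldecahydroazulene-4,6,7-triol 6,7-acetonide
Product: 22 (3aS,4R,6S,7S,8aR)-4,6,7-trihydroxy-5,5-dimethoxy-6,8a-dimethyloctahydroazulen-3(2H)-one 6,7-acetonide
Conditions: pyridinium p-toluenesulfonate (10 mol %), acetone/H2O 20:1, 0 °C to rt
Reagents that add atoms: water O
Why: Acid-catalysed ketal cleavage in wet acetone: the C4 ketal of a simple cyclopentanone should cleave far faster than the C7 ketal, whose oxocarbenium ion is destabilised by C–O bonds on both neighbouring carbons, while the acetonide is held by the acetone solvent and the mild acid should not epimerise C5.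

Step 15
Reactants: 22 (3aS,4R,6S,7S,8aR)-4,6,7-trihydroxy-5,5-dimethoxy-6,8a-dimethyloctahydroazulen-3(2H)-one 6,7-acetonide
Product: 23 (3R,3aS,4R,6S,7S,8aR)-5,5-dimethoxy-6,8a-dimethyl-3-(propan-2-yl)decahydroazulene-3,4,6,7-tetrol 6,7-acetonide
Conditions: i-PrMgCl (4 equiv), CeCl3 (4 equiv), THF, -78 to -20 °C; aq. NH4Cl
Reagents that add atoms: isopropylmagnesium chloride CC(C)[Mg]Cl
Why: Organocerium 1,2-addition: the weakly basic reagent formed from i-PrMgCl and CeCl3 should add to the C4 ketone from the α-face, anti to the C5–C6 bond that covers the β-face, so that the new hydroxyl is β (cis to C6) and C5 is neither enolised nor epimerised.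

Step 16
Reactants: 23 (3R,3aS,4R,6S,7S,8aR)-5,5-dimethoxy-6,8a-dimethyl-3-(propan-2-yl)decahydroazulene-3,4,6,7-tetrol 6,7-acetonide; 24 4-acetoxybenzoyl chloride
Product: 25 (3R,3aS,4R,6S,7S,8aR)-3,6,7-trihydroxy-5,5-dimethoxy-6,8a-dimethyl-3-(propan-2-yl)decahydroazulen-4-yl 4-acetoxybenzoate 6,7-acetonide
Conditions: 24 (2 equiv), pyridine, 4-(dimethylamino)pyridine (0.3 equiv), CH2Cl2, rt to 40 °C
Reagents that add atoms: none
Why: Nucleophile-catalysed acylation with an aroyl chloride should esterify the secondary C6 hydroxyl, the tertiary C4 hydroxyl being unreactive under these conditions.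

Step 17
Reactants: 25 (3R,3aS,4R,6S,7S,8aR)-3,6,7-trihydroxy-5,5-dimethoxy-6,8a-dimethyl-3-(propan-2-yl)decahydroazulen-4-yl 4-acetoxybenzoate 6,7-acetonide
Product: 26 (3R,3aS,4R,6S,7S,8aR)-3,6,7-trihydroxy-6,8a-dimethyl-5-oxo-3-(propan-2-yl)decahydroazulen-4-yl 4-hydroxybenzoate
Conditions: 2 M aq. HCl, MeOH, rt to 45 °C
Reagents that add atoms: water O
Why: Acid hydrolysis and methanolysis should remove the acetonide, the C7 dimethyl ketal and the phenolic acetate in one operation, while the hindered secondary aroate and the C6 stereocentre next to the ketone are stable to acid, giving the target.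

**Compound list**

1 | 3-methylcyclopent-2-en-1-one | CC1=CC(=O)CC1 | starting material
2 | (R)-3-methylcyclopent-2-en-1-ol | O[C@H]1C=C(C)CC1 | intermediate
3 | triethyl orthoacetate | CC(OCC)(OCC)OCC | starting material
4 | ketene acetal: 1-ethoxy-1-{[(R)-3-methylcyclopent-2-en-1-yl]oxy}ethene | C=C(OCC)O[C@H]1C=C(C)CC1 | intermediate (not isolated)
5 | ethyl 2-[(R)-1-methylcyclopent-2-en-1-yl]acetate | CCOC(=O)C[C@@]1(C)CCC=C1 | intermediate
6 | 2-[(R)-1-methylcyclopent-2-en-1-yl]acetaldehyde | O=CC[C@@]1(C)CCC=C1 | intermediate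
7 | (R)-3-[(Z)-3-iodobut-2-en-1-yl]-3-methylcyclopent-1-ene | C/C(I)=C/C[C@@]1(C)CCC=C1 | intermediate
8 | dimethyl oxalate | COC(=O)C(=O)OC | starting material
9 | vinyllithium: (E)-2-lithio-4-[(R)-1-methylcyclopent-2-en-1-yl]but-2-ene | C/C([Li])=C/C[C@@]1(C)CCC=C1 | intermediate (not isolated)
10 | methyl (Z)-3-methyl-5-[(R)-1-methylcyclopent-2-en-1-yl]-2-oxopent-3-enoate | COC(=O)C(=O)/C(C)=C\C[C@@]1(C)CCC=C1 | intermediate
11 | methyl (Z)-2,2-dimethoxy-3-methyl-5-[(R)-1-methylcyclopent-2-en-1-yl]pent-3-enoate | COC(=O)C(OC)(OC)/C(C)=C\C[C@@]1(C)CCC=C1 | intermediate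
12 | B-alkyl-9-BBN adduct of 11, boron on the ring carbon remote from the quaternary carbon | COC(=O)C(OC)(OC)/C(C)=C\C[C@@]1(C)CCC(B2C3CCCC2CCC3)C1 | intermediate (not isolated)
13 | methyl (Z)-5-[(1R)-3-hydroxy-1-methylcyclopentyl]-2,2-dimethoxy-3-methylpent-3-enoate (both carbinol epimers) | COC(=O)C(OC)(OC)/C(C)=C\C[C@@]1(C)CCC(O)C1 | intermediate
14 | (3R)-3-[(Z)-5-hydroxy-4,4-dimethoxy-3-methylpent-2-en-1-yl]-3-methylcyclopentan-1-ol (both carbinol epimers) | OCC(OC)(OC)/C(C)=C\C[C@@]1(C)CCC(O)C1 | intermediate
15 | (Z)-2,2-dimethoxy-3-methyl-5-[(R)-1-methyl-3-oxocyclopentyl]pent-3-enal | O=CC(OC)(OC)/C(C)=C\C[C@@]1(C)CCC(=O)C1 | intermediate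
16 | aldol adduct: (8aR)-4-hydroxy-5,5-dimethoxy-6,8a-dimethyl-1,2,3a,4,8,8a-hexahydroazulen-3(5H)-one (mixture at C3a and C4) | O=C1CC[C@]2(C)CC=C(C)C(OC)(OC)C(O)C12 | intermediate (not isolated)
17 | (8aR)-5,5-dimethoxy-6,8a-dimethyl-1,2,8,8a-tetrahydroazulen-3(5H)-one | O=C1CC[C@]2(C)CC=C(C)C(OC)(OC)C=C12 | intermediate
18 | (6S,7S,8aR)-6,7-dihydroxy-5,5-dimethoxy-6,8a-dimethyl-1,2,6,7,8,8a-hexahydroazulen-3(5H)-one | O=C1CC[C@]2(C)C[C@H](O)[C@](C)(O)C(OC)(OC)C=C12 | intermediate
19 | (6S,7S,8aR)-3,3,5,5-tetramethoxy-6,8a-dimethyl-1,2,3,5,6,7,8,8a-octahydroazulene-6,7-diol 6,7-acetonide | COC1(OC)CC[C@]2(C)C[C@@H]3OC(C)(C)O[C@]3(C)C(OC)(OC)C=C12 | intermediate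
20 | alkylborane: 19 with H added at C3a (α) and BH2 at C4 (α) | COC1(OC)CC[C@]2(C)C[C@@H]3OC(C)(C)O[C@]3(C)C(OC)(OC)[C@H](B)[C@H]21 | intermediate (not isolated)
21 | (3aS,4R,6S,7S,8aR)-3,3,5,5-tetramethoxy-6,8a-dimethyldecahydroazulene-4,6,7-triol 6,7-acetonide | COC1(OC)CC[C@]2(C)C[C@@H]3OC(C)(C)O[C@]3(C)C(OC)(OC)[C@H](O)[C@H]21 | intermediate
22 | (3aS,4R,6S,7S,8aR)-4,6,7-trihydroxy-5,5-dimethoxy-6,8a-dimethyloctahydroazulen-3(2H)-one 6,7-acetonide | O=C1CC[C@]2(C)C[C@@H]3OC(C)(C)O[C@]3(C)C(OC)(OC)[C@H](O)[C@H]21 | intermediate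
23 | (3R,3aS,4R,6S,7S,8aR)-5,5-dimethoxy-6,8a-dimethyl-3-(propan-2-yl)decahydroazulene-3,4,6,7-tetrol 6,7-acetonide | CC(C)[C@]1(O)CC[C@]2(C)C[C@@H]3OC(C)(C)O[C@]3(C)C(OC)(OC)[C@H](O)[C@H]21 | intermediate
24 | 4-acetoxybenzoyl chloride | CC(=O)Oc1ccc(cc1)C(Cl)=O | starting material
25 | (3R,3aS,4R,6S,7S,8aR)-3,6,7-trihydroxy-5,5-dimethoxy-6,8a-dimethyl-3-(propan-2-yl)decahydroazulen-4-yl 4-acetoxybenzoate 6,7-acetonide | CC(C)[C@]1(O)CC[C@]2(C)C[C@@H]3OC(C)(C)O[C@]3(C)C(OC)(OC)[C@H](OC(=O)c4ccc(OC(C)=O)cc4)[C@H]21 | intermediate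
26 | (3R,3aS,4R,6S,7S,8aR)-3,6,7-trihydroxy-6,8a-dimethyl-5-oxo-3-(propan-2-yl)decahydroazulen-4-yl 4-hydroxybenzoate | CC(C)[C@]1(O)CC[C@]2(C)C[C@H](O)[C@](C)(O)C(=O)[C@H](OC(=O)c3ccc(O)cc3)[C@H]21 | target

**Step count and risks**

Total steps: 17. Longest linear sequence: 17 steps (1 to 26).

Steps most likely to fail:

1. Step 13. The C5=C6 alkene lies between three fully substituted carbons (C1, C4, C7), so hydroboration may stall, and the α-acetonide may compete with the β-methyl groups and erode facial selectivity. The fallback sets out from 18 and comes back at 22, so that steps 12 to 14 are skipped. Treatment of 18 with Me2C(OMe)2 and pyridinium p-toluenesulfonate in acetone protects only the diol and should give the enone acetonide F1. Copper-catalysed conjugate borylation of this enone (CuCl 10 mol %, Xantphos, NaOt-Bu, B2pin2, MeOH, THF, rt) needs no masking of C4 and uses the enone polarisation instead of an isolated hindered alkene; boron should add to C6 from the α-face and the copper enolate is protonated at C5, giving the β-boryl ketone F2. Oxidation with NaBO3·4H2O, with retention at C6, would return 22.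

2. Step 17. Hydrolysis of the C7 ketal is slowed by the C–O bonds on both neighbouring carbons, and acid strong enough to cleave it may shift or cleave the C6 ester or dehydrate the tertiary alcohols. The fallback sets out from 23 and comes back at 26. The C7 ketal is removed before the ester is introduced, with TsOH·H2O in acetone/H2O at 50 °C, where the acetone solvent keeps the acetonide in place, giving the α-hydroxy ketone acetonide F3. Acylation of the now less hindered C6 hydroxyl with 24 (pyridine, 4-(dimethylamino)pyridine, CH2Cl2) should give the aroate acetonide F4. Brief treatment with HCl in MeOH at rt then only has to remove the acetonide and the phenolic acetate to give 26.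

3. Step 15. Retro-aldol opening of the C6 alkoxide, enolisation at C3, or reduction by β-hydride transfer may compete with the slow addition of a secondary alkyl nucleophile to the hindered ketone. The fallback sets out from 22 and comes back at 23. The three-carbon unit is added as an sp2 nucleophile that cannot donate hydride and adds faster: 2-propenylmagnesium bromide with CeCl3 in THF at -78 °C should give, with the same facial preference, the isopropenyl carbinol F5. Hydrogenation of the 1,1-disubstituted alkene (H2, Pd/C, EtOAc) would then give 23.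

**Further compounds**

F1 | step 13 | enone acetonide: (6S,7S,8aR)-6,7-dihydroxy-5,5-dimethoxy-6,8a-dimethyl-1,2,6,7,8,8a-hexahydroazulen-3(5H)-one 6,7-acetonide | O=C1CC[C@]2(C)C[C@@H]3OC(C)(C)O[C@]3(C)C(OC)(OC)C=C12
F2 | step 13 | β-boryl ketone: 22 with a pinacolboronate in place of the C4 hydroxyl of the azulenone (same configuration) | O=C1CC[C@]2(C)C[C@@H]3OC(C)(C)O[C@]3(C)C(OC)(OC)[C@H](B4OC(C)(C)C(C)(C)O4)[C@H]21
F3 | step 17 | α-hydroxy ketone acetonide: (3R,3aS,4R,6S,7S,8aR)-3,4,6,7-tetrahydroxy-6,8a-dimethyl-3-(propan-2-yl)octahydroazulen-5(1H)-one 6,7-acetonide | CC(C)[C@]1(O)CC[C@]2(C)C[C@@H]3OC(C)(C)O[C@]3(C)C(=O)[C@H](O)[C@H]21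
F4 | step 17 | aroate acetonide: (3R,3aS,4R,6S,7S,8aR)-3,6,7-trihydroxy-6,8a-dimethyl-5-oxo-3-(propan-2-yl)decahydroazulen-4-yl 4-acetoxybenzoate 6,7-acetonide | CC(C)[C@]1(O)CC[C@]2(C)C[C@@H]3OC(C)(C)O[C@]3(C)C(=O)[C@H](OC(=O)c4ccc(OC(C)=O)cc4)[C@H]21
F5 | step 15 | isopropenyl carbinol: 23 with prop-1-en-2-yl in place of propan-2-yl (same configuration) | C=C(C)[C@]1(O)CC[C@]2(C)C[C@@H]3OC(C)(C)O[C@]3(C)C(OC)(OC)[C@H](O)[C@H]21
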